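Two questions stand over this flask: what has stopped it by the asked time, and how much product it holds then. Two chemists answer differently.

| flask | substrate | partner | free catalyst | remark | time |
|---|---|---|---|---|---|
| larch | 6 mM | 6 mM | 0.24 mM | run made earlier |  |
| cedar | 9 mM | 6 mM | 0.24 mM | run made earlier |  |
| oak | 12 mM | 6 mM | 0.36 mM | run made earlier |  |
| flask | 12 mM | 6.00 mM | 0.24 mM |  | 3.0 d |

| run | time / d | product / % | substrate / % |
|---|---|---|---|
| larch | 0.250 | 39 | 62 |
| larch | 0.417 | 50 | 50 |
| larch | 0.625 | 53 | 45 |
| larch | 1.04 | 58 | 42 |
| larch | 1.67 | 60 | 41 |
| larch | 3.00 | 59 | 41 |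
| cedar | 0.250 | 29 | 69 |
| cedar | 0.417 | 37 | 66 |
| cedar | 0.625 | 43 | 57 |
| cedar | 1.04 | 45 | 56 |
| cedar | 1.67 | 50 | 54 |
| cedar | 3.00 | 46 | 51 |
| oak | 0.250 | 30 | 72 |
| oak | 0.417 | 31 | 66 |
| oak | 0.833 | 41 | 64 |
| oak | 1.67 | 38 | 63 |
| oak | 3.00 | 37 | 58 |

(readings scatter by 2 percentage points)

1. which holds at 3.0 d: what has brought the reaction to rest, or that it has not come to rest (no working catalyst is left / it is still moving / the partner has run out first / all of the substrate has reacted / forward and back rates have come level)
2. how much product there is at 3.0 d, in percent of the substrate charged

- the reaction counts as stopped when no species that holds the substrate changes by six tenths of a point or more over the second half of the time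

The first calls the partner the limiting reagent: this flask has 6.00 mM of it against 12 mM of substrate, so product should climb to 50.0% of the substrate and stop there. The second points to oak, with the same substrate and partner and more catalyst: its product reads 41% at 0.833 d and 37% at 3.00 d, no rise, and 13 percentage points short of that mark. So the second holds that forward and back rates come level, and measures this by a balance number: c(product)·c(product)/(c(substrate)·c(partner)), assuming one by-product per product and taking c(partner) as its charge less the product.

The last readings give 2.07 for larch, 2.01 for cedar and 1.82 for oak, on average 1.96. Solving that balance for this flask, my own reckoning gives 4.57 mM of product, or 38.1%. Larch, with the same catalyst charge as this flask, reads 60% at 1.67 d and 59% at 3.00 d, level within the scatter before the 3.0 d asked of this flask.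

The forecast takes the second side, a little higher than my figure: forward and back rates have come level, with 39%, since “The near-constant quotient points to equilibrium”.

The result for this flask: forward and back rates have come level, with 37.6% product at 3.0 d. Over the second half of the time, nothing holding the substrate moves by more than 0.091 points. Worked from this flask's end amounts, the balance number comes to 2.13.

    partner + free catalyst ⇌ catalyst intermediate A (K = 210 L mol⁻¹, k = 4840 L mol⁻¹ h⁻¹)
    catalyst intermediate A ⇌ by-product + catalyst intermediate B (K = 0.0280 M, k = 23.4 h⁻¹)
    catalyst intermediate B ⇌ catalyst intermediate C (K = 0.690, k = 23.6 h⁻¹)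
    substrate + catalyst intermediate C ⇌ catalyst intermediate D (K = 140 L mol⁻¹, k = 1.72 × 10⁵ L mol⁻¹ h⁻¹)
    catalyst intermediate D ⇌ free catalyst + product (K = 0.00390 M, k = 21.7 h⁻¹)

For a neighbour flask with 30 mM of substrate, the balance number from the runs gives 5.40 mM, or 18.0%. The computed result is 17.7%, close to the 20.0% the partner allows there, with 8.8% of that neighbour's partner left: this is where the first chemist's view comes near.

The runs were generated by integration for an exercise; scatter was added.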